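**Retrosynthetic overview**
1. Feature: ring A of the methoxyflavone half (C4a, C5–C8, C8a) is a phloroglucinol methylated only at O7. C7 can therefore travel through a tetraketide chain as the methyl enol ether that the target keeps, and ring A is built by Claisen closure C4a–C8a.
2. Last disconnections: the three benzyl ethers (hydrogenolysis), then O1–C2 of ring C of the methoxyflavone (cyclodehydration of aryl β-diketone 12).
3. Ring A: Claisen closure of open-chain ester 11. Free 11 can close in several ways under acid or base, and a glutaconate acyl donor would only protonate a diketone dianion. So 11 is stored as its enol lactone, the 4-methoxy-2-pyranone 10, and released by Mg(OMe)2 in the flask in which it cyclises.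
4. 10 comes from dilithiated 6-acetonyl-4-methoxypyranone 9 and benzoate 7. 7 comes from SNAr of 8-hydroxy-tri-O-benzylapigenin 5 on methyl 4-fluorobenzoate. 5 comes from apigenin by benzylation, C8 iodination and borylation–oxidation.
5. Ring order: the apigenin rings and the carrier pyranone are bought; ring A of the second flavone is formed in step 7, its ring C in step 8.

Key step: step 7

Assumption: β-dicarbonyl compounds 10, 11 and 12 are drawn as keto tautomers; 11 is present in the flask as a magnesium polyenolate in equilibrium with its ester-conjugated double-bond isomer, and all these forms feed the same ring closure.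

**Step 1**
Reactants: 1 apigenin
Product: 2 5,7,4'-tri-O-benzylapigenin
Conditions: BnBr (4 equiv), K2CO3, DMF, 80 °C
Reagents that add atoms: benzyl bromide, BrCc1ccccc1
Why: Williamson ether synthesis on the three phenoxides; the hydrogen-bonded 5-OH reacts last and is driven to completion by excess bromide and heat in DMF.

**Step 2**
Reactants: 2 5,7,4'-tri-O-benzylapigenin
Product: 3 8-iodo-5,7,4'-tri-O-benzylapigenin
Conditions: NIS (1.1 equiv), TFA (cat.), CH2Cl2–MeCN, 0 °C to rt, dark
Reagents that add atoms: N-iodosuccinimide, O=C1CCC(=O)N1I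
Why: Electrophilic aromatic iodination; the dialkoxy ring A is the most electron-rich arene, and with O5 alkylated (no chelated phenol directing to C6) 5,7-dialkoxyflavones are attacked at C8.

**Step 3**
Reactants: 3 8-iodo-5,7,4'-tri-O-benzylapigenin
Product: 5 8-hydroxy-5,7,4'-tri-O-benzylapigenin, via pinacol boronate 4 (not isolated)
Conditions: B2pin2, PdCl2(dppf) (5 mol%), KOAc, 1,4-dioxane, 90 °C; then 30% H2O2, aq. NaOH, THF, 0 °C
Reagents that add atoms: bis(pinacolato)diboron, CC1(C)OB(OC1(C)C)B1OC(C)(C)C(C)(C)O1; hydrogen peroxide, OO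
Why: Miyaura borylation of the aryl iodide followed by boronate oxidation (1,2-shift of the aryl group from boron to oxygen) should place the phenol at C8 without touching the benzyl ethers.

**Step 4**
Reactants: 5 8-hydroxy-5,7,4'-tri-O-benzylapigenin; 6 methyl 4-fluorobenzoate
Product: 7 methyl 4-(5,7,4'-tri-O-benzylapigenin-8-yloxy)benzoate
Conditions: K2CO3, DMSO, 110 °C
Reagents that add atoms: none
Why: Nucleophilic aromatic substitution (SNAr); the electron-rich C8 phenoxide displaces fluoride para to the ester through a Meisenheimer adduct.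

**Step 5**
Reactants: 8 4-methoxy-6-methyl-2H-pyran-2-one
Product: 9 4-methoxy-6-(2-oxopropyl)-2H-pyran-2-one
Conditions: LDA (1.1 equiv), THF, −78 °C; MeC(O)N(OMe)Me, −78 to −20 °C; aq. NH4Cl
Reagents that add atoms: N-methoxy-N-methylacetamide, CC(=O)N(C)OC
Why: Vinylogous deprotonation of the 6-methyl group gives an extended enolate that is acylated at the exocyclic carbon by the Weinreb amide; the chelated tetrahedral adduct holds the ketone back until work-up.

**Step 6**
Reactants: 9 4-methoxy-6-(2-oxopropyl)-2H-pyran-2-one; 7 methyl 4-(5,7,4'-tri-O-benzylapigenin-8-yloxy)benzoate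
Product: 10 4-methoxy-6-{2,4-dioxo-4-[4-(5,7,4'-tri-O-benzylapigenin-8-yloxy)phenyl]butyl}-2H-pyran-2-one
Conditions: 9 (2.2 equiv), LDA (4.4 equiv), THF, −78 to 0 °C; then 7, −78 to 0 °C; aq. NH4Cl
Reagents that add atoms: none
Why: Hauser–Harris acylation of a 1,3-dianion: the terminal carbanion of dilithiated 9 attacks the non-enolisable aryl ester, the second equivalent of dianion takes up the acidic proton of the new β-diketone, and the pyranone is shielded as part of the extended enolate.

**Step 7**
Reactants: 10 4-methoxy-6-{2,4-dioxo-4-[4-(5,7,4'-tri-O-benzylapigenin-8-yloxy)phenyl]butyl}-2H-pyran-2-one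
Product: 12 1-(2,6-dihydroxy-4-methoxyphenyl)-3-[4-(5,7,4'-tri-O-benzylapigenin-8-yloxy)phenyl]propane-1,3-dione, via open-chain ester 11 (not isolated)
Conditions: Mg(OMe)2 (8 equiv), MeOH–THF, 65 °C; then cold 1 M HCl
Reagents that add atoms: magnesium methoxide, CO[Mg]OC (its methoxide becomes the ester OMe of 11 and leaves again on ring closure; 12 keeps no reagent atom)
Why: Methoxide adds to the lactone carbonyl of the magnesium-chelated pyranone and the ring opens to the chelate of methyl (E)-3-methoxy-5,7,9-trioxonon-3-enoate 11, in which the former pyranone 4-OMe is the C3 enol ether that holds C2 and C5 cis. In the fully enolised triketonate the carbon between the C5 and C7 carbonyls (flavone C4a) attacks the ester carbon C1 (flavone C8a), methoxide leaves and the cyclohexenedione enolises to the 2-acyl-5-methoxyresorcinol, so ring A closes by a 6-exo-trig Claisen condensation. The closest known reactions are the Claisen cyclisation of 3,5,7-triketo esters to acylphloroglucinols and the magnesium methoxide conversion of 6-(2-oxoalkyl)pyran-2-ones into acylphloroglucinols. No stereocentre is formed. The step needs Claisen closure to win over aldol closure of C2 onto the C7 ketone and over addition–elimination of C8 at C3: excess magnesium methoxide keeps C5, C7 and C9 as chelated enolates, so the ester is the only electrophile left and only C6 reaches it through a six-membered transition state. The new ring is symmetric about its acyl group, so the later pyranone closure has no regiochemical choice.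

**Step 8**
Reactants: 12 1-(2,6-dihydroxy-4-methoxyphenyl)-3-[4-(5,7,4'-tri-O-benzylapigenin-8-yloxy)phenyl]propane-1,3-dione
Product: 13 5-hydroxy-7-methoxy-2-[4-(5,7,4'-tri-O-benzylapigenin-8-yloxy)phenyl]-4H-chromen-4-one
Conditions: p-TsOH·H2O (10 mol%), toluene, 80 °C
Reagents that add atoms: none
Why: Acid-catalysed cyclodehydration of an o-hydroxyaryl β-diketone (the closing step of the Baker–Venkataraman flavone synthesis): either of the two equivalent phenols adds to the aryl ketone and the hemiketal loses water.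

**Step 9**
Reactants: 13 5-hydroxy-7-methoxy-2-[4-(5,7,4'-tri-O-benzylapigenin-8-yloxy)phenyl]-4H-chromen-4-one
Product: 14 5-hydroxy-7-methoxy-2-{4-[(5,7-dihydroxy-2-(4-hydroxyphenyl)-4-oxo-4H-chromen-8-yl)oxy]phenyl}-4H-chromen-4-one (target CNP0424791.0)
Conditions: H2 (1 atm), 10% Pd/C, THF–MeOH, rt
Reagents that add atoms: none
Why: Catalytic hydrogenolysis of the three benzyl ethers; the aryl methyl ether, the diaryl ether and the flavone C2=C3 bonds should survive these mild conditions.

**Compound list**
1 | apigenin | O=c1cc(-c2ccc(O)cc2)oc2cc(O)cc(O)c12 | starting material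
2 | 5,7,4'-tri-O-benzylapigenin | O=c1cc(-c2ccc(OCc3ccccc3)cc2)oc2cc(OCc3ccccc3)cc(OCc3ccccc3)c12 | intermediate
3 | 8-iodo-5,7,4'-tri-O-benzylapigenin | O=c1cc(-c2ccc(OCc3ccccc3)cc2)oc2c(I)c(OCc3ccccc3)cc(OCc3ccccc3)c12 | intermediate
4 | 5,7,4'-tri-O-benzylapigenin-8-yl pinacol boronate | O=c1cc(-c2ccc(OCc3ccccc3)cc2)oc2c(B3OC(C)(C)C(C)(C)O3)c(OCc3ccccc3)cc(OCc3ccccc3)c12 | intermediate
5 | 8-hydroxy-5,7,4'-tri-O-benzylapigenin | O=c1cc(-c2ccc(OCc3ccccc3)cc2)oc2c(O)c(OCc3ccccc3)cc(OCc3ccccc3)c12 | intermediate
6 | methyl 4-fluorobenzoate | COC(=O)c1ccc(F)cc1 | starting material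
7 | methyl 4-(5,7,4'-tri-O-benzylapigenin-8-yloxy)benzoate | COC(=O)c1ccc(Oc2c(OCc3ccccc3)cc(OCc3ccccc3)c3c(=O)cc(-c4ccc(OCc5ccccc5)cc4)oc23)cc1 | intermediate
8 | 4-methoxy-6-methyl-2H-pyran-2-one | COc1cc(=O)oc(C)c1 | starting material
9 | 4-methoxy-6-(2-oxopropyl)-2H-pyran-2-one | COc1cc(=O)oc(CC(C)=O)c1 | intermediate
10 | 4-methoxy-6-{2,4-dioxo-4-[4-(5,7,4'-tri-O-benzylapigenin-8-yloxy)phenyl]butyl}-2H-pyran-2-one | COc1cc(=O)oc(CC(=O)CC(=O)c2ccc(Oc3c(OCc4ccccc4)cc(OCc4ccccc4)c4c(=O)cc(-c5ccc(OCc6ccccc6)cc5)oc34)cc2)c1 | intermediate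
11 | methyl (E)-3-methoxy-5,7,9-trioxo-9-[4-(5,7,4'-tri-O-benzylapigenin-8-yloxy)phenyl]non-3-enoate | COC(=O)C/C(OC)=C\C(=O)CC(=O)CC(=O)c1ccc(Oc2c(OCc3ccccc3)cc(OCc3ccccc3)c3c(=O)cc(-c4ccc(OCc5ccccc5)cc4)oc23)cc1 | intermediate
12 | 1-(2,6-dihydroxy-4-methoxyphenyl)-3-[4-(5,7,4'-tri-O-benzylapigenin-8-yloxy)phenyl]propane-1,3-dione | COc1cc(O)c(C(=O)CC(=O)c2ccc(Oc3c(OCc4ccccc4)cc(OCc4ccccc4)c4c(=O)cc(-c5ccc(OCc6ccccc6)cc5)oc34)cc2)c(O)c1 | intermediate
13 | 5-hydroxy-7-methoxy-2-[4-(5,7,4'-tri-O-benzylapigenin-8-yloxy)phenyl]-4H-chromen-4-one | COc1cc(O)c2c(=O)cc(-c3ccc(Oc4c(OCc5ccccc5)cc(OCc5ccccc5)c5c(=O)cc(-c6ccc(OCc7ccccc7)cc6)oc45)cc3)oc2c1 | intermediate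
14 | 5-hydroxy-7-methoxy-2-{4-[(5,7-dihydroxy-2-(4-hydroxyphenyl)-4-oxo-4H-chromen-8-yl)oxy]phenyl}-4H-chromen-4-one | COc1cc(O)c2c(=O)cc(-c3ccc(Oc4c(O)cc(O)c5c(=O)cc(-c6ccc(O)cc6)oc45)cc3)oc2c1 | target

**Step count**
Total steps: 9. Longest linear sequence: 8 (steps 1–4 and 6–9 from apigenin); step 5 is a one-step side branch from the commercial pyranone 8.

**Steps most likely to fail**

Step 7. The pyranone may resist methanolysis once its side chain is enolised into the ring, methoxide may add at C6 instead of the lactone carbonyl, or the released chain may close by aldol or be cut by retro-Claisen cleavage. The fallback builds ring A from a purchased arene by acyl migration. It sets out from 7 and comes back at 12. Saponification of 7 (LiOH, THF–H2O) should give 4-(5,7,4'-tri-O-benzylapigenin-8-yloxy)benzoic acid F1. Coupling with commercial 2',6'-dihydroxy-4'-methoxyacetophenone (EDC·HCl, DMAP, CH2Cl2) should give the mono-ester 2-acetyl-3-hydroxy-5-methoxyphenyl 4-(5,7,4'-tri-O-benzylapigenin-8-yloxy)benzoate F2. A Baker–Venkataraman O-to-C acyl shift (KOH, pyridine, 50 °C, or LiHMDS, THF) should then give 12.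

Step 6. The terminal carbanion may be quenched by proton transfer, may add to the flavone C2 or may react too slowly with the donor-substituted benzoate; the pyranone ring may also be metalated. The fallback replaces acylation by aldol addition and oxidation. It sets out from 5 and 9 and comes back at 10. SNAr of 5 on 4-fluorobenzaldehyde (K2CO3, DMF, 100 °C) should give 4-(5,7,4'-tri-O-benzylapigenin-8-yloxy)benzaldehyde F3. Addition of dilithiated 9 (1.2 equiv, THF, −78 °C), which needs no second equivalent because the aldolate is not acidic, should give the racemic β-hydroxy ketone 6-{4-hydroxy-2-oxo-4-[4-(5,7,4'-tri-O-benzylapigenin-8-yloxy)phenyl]butyl}-4-methoxy-2H-pyran-2-one F4. Dess–Martin oxidation should then give 10.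

Step 4. Substitution at the doubly ortho-substituted phenoxide may be slow, and at the required temperature the methyl ester may be hydrolysed or transesterified by the phenoxide. The fallback reverses the roles of the partners. It sets out from 3 and comes back at 7: copper-catalysed Ullmann diaryl ether coupling of iodide 3 with methyl 4-hydroxybenzoate (CuI, picolinic acid, K3PO4, DMSO, 90 °C) should give 7 directly and makes step 3 unnecessary; no new compound is formed on the way.

**Further compounds**
F1 | step 7 | 4-(5,7,4'-tri-O-benzylapigenin-8-yloxy)benzoic acid | OC(=O)c1ccc(Oc2c(OCc3ccccc3)cc(OCc3ccccc3)c3c(=O)cc(-c4ccc(OCc5ccccc5)cc4)oc23)cc1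
F2 | step 7 | 2-acetyl-3-hydroxy-5-methoxyphenyl 4-(5,7,4'-tri-O-benzylapigenin-8-yloxy)benzoate | COc1cc(O)c(C(C)=O)c(OC(=O)c2ccc(Oc3c(OCc4ccccc4)cc(OCc4ccccc4)c4c(=O)cc(-c5ccc(OCc6ccccc6)cc5)oc34)cc2)c1
F3 | step 6 | 4-(5,7,4'-tri-O-benzylapigenin-8-yloxy)benzaldehyde | O=Cc1ccc(Oc2c(OCc3ccccc3)cc(OCc3ccccc3)c3c(=O)cc(-c4ccc(OCc5ccccc5)cc4)oc23)cc1
F4 | step 6 | 6-{4-hydroxy-2-oxo-4-[4-(5,7,4'-tri-O-benzylapigenin-8-yloxy)phenyl]butyl}-4-methoxy-2H-pyran-2-one (racemic) | COc1cc(=O)oc(CC(=O)CC(O)c2ccc(Oc3c(OCc4ccccc4)cc(OCc4ccccc4)c4c(=O)cc(-c5ccc(OCc6ccccc6)cc5)oc34)cc2)c1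
F0 | step 4 | none | none
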